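**Plan**
- The three ester C–O bonds (O–C6 of each bicyclic unit) are cut first, giving a cyclobutane tricarboxylate core and three copies of one 2,4,7-trimethyl-octahydrocyclopenta[c]pyridin-6-ol. Forward, the units are attached one at a time by Mitsunobu esterification with inversion at C6, each after release of one carboxyl from a benzyl / tert-butyl / 2-(trimethylsilyl)ethyl triester.
- In the amino alcohol the piperidine bond C4–C4a is cut. C4a is β to a C6 ketone and C4 (with its methyl, next to C3 and N2) is the Markovnikov radical carbon of an N-allyl group, so the ring closes by radical conjugate addition onto a 4-(aminomethyl)-5-methylcyclopent-2-enone made from 2-methylcyclopentenone and nitromethane.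
- In the core the cyclobutane bond between the aryl-bearing carbon and the methyl-bearing quaternary carbon is traced back to a pyrrolidine with NH between these carbons. The pyrrolidine comes from an azomethine ylide cycloaddition of a vanillin/alanine ester imine with a 3-methylocta-2,6-dienedioate, and nitrogen extrusion contracts it.
- Ring order: cyclopentanone, then piperidine (bicyclic unit); pyrrolidine, then cyclobutane; the units are then attached and the phenol is freed together with the last carboxyl.
- Stereochemistry: C7a from the enantioselective nitromethane addition, C7 by equilibration, C4a and C4 in the radical closure, C6 by hydride delivery followed by Mitsunobu inversion. In the core, the quaternary carbon, the side-chain carbon and the ester-bearing CH come from the ligand-controlled endo cycloaddition, the aryl carbon from equilibration to the trans isomer, and all four are carried through a stereoretentive ring contraction.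

Key step: step 6

Assumption: each chiral catalyst (the amine of step 1, the ligand of step 13) is used as the enantiomer that gives the drawn absolute configuration; the sense of induction is taken from the usual model, and the mirror-image catalyst is used if it proves opposite.

**Step 1**
Reactants: 1 2-methylcyclopent-2-en-1-one; 2 nitromethane
Product: 3 (2R,3S)-2-methyl-3-(nitromethyl)cyclopentan-1-one (trans)
Conditions: 9-amino-9-deoxy-epi-cinchona primary amine (10 mol %), PhCO2H (20 mol %), MeNO2 (5 equiv), toluene, 40 °C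
Reagents that add atoms: none
Why: Iminium-activated asymmetric Michael addition of nitromethane should set C3 (later C7a) under catalyst control, and the epimerisable α-methyl centre should settle trans to the new substituent under the amine conditions.

**Step 2**
Reactants: 3 (2R,3S)-2-methyl-3-(nitromethyl)cyclopentan-1-one
Product: 4 tert-butyl {[(1S,2R)-2-methyl-3-oxocyclopentyl]methyl}carbamate
Conditions: H2 (1 atm), Raney Ni, Boc2O, MeOH, rt
Reagents that add atoms: di-tert-butyl dicarbonate, CC(C)(C)OC(=O)OC(=O)OC(C)(C)C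
Why: Nitro hydrogenation with in situ carbamate capture should give the protected amine, since a cyclic imine with the ring ketone would need a bridgehead C=N (Bredt's rule) and the ketone is reduced far more slowly than the nitro group.

**Step 3**
Reactants: 4 tert-butyl {[(1S,2R)-2-methyl-3-oxocyclopentyl]methyl}carbamate
Product: 5 tert-butyl {[(1S,2R)-3-(tert-butyldimethylsilyloxy)-2-methylcyclopent-3-en-1-yl]methyl}carbamate (enol ether double bond toward the ring CH2)
Conditions: LiN(i-Pr)2 (2.2 equiv), THF, −78 °C; t-BuMe2SiCl (1.1 equiv), DMPU, −78 to 0 °C; aq. NaHCO3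
Reagents that add atoms: tert-butyldimethylsilyl chloride, CC(C)(C)[Si](C)(C)Cl
Why: Kinetic deprotonation of the N-lithiated carbamate should take place at the unsubstituted α-CH2, and O-silylation of this enolate fixes the regiochemistry for the later desaturation and masks the ketone for the N-alkylation, the lithium carbamate being reprotonated on work-up.

**Step 4**
Reactants: 5 silyl enol ether carbamate; 6 allyl bromide
Product: 7 tert-butyl allyl{[(1S,2R)-3-(tert-butyldimethylsilyloxy)-2-methylcyclopent-3-en-1-yl]methyl}carbamate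
Conditions: NaH, DMF/THF, 0 °C to rt
Reagents that add atoms: none
Why: N-alkylation of the carbamate anion should be clean because the only other acidic position, the ketone α-carbon, is blocked as the silyl enol ether.

**Step 5**
Reactants: 7 N-allyl silyl enol ether
Product: 8 tert-butyl allyl{[(1S,5R)-5-methyl-4-oxocyclopent-2-en-1-yl]methyl}carbamate (trans enone)
Conditions: Pd(OAc)2 (1.05 equiv), MeCN, rt to 40 °C
Reagents that add atoms: none
Why: Saegusa–Ito oxidation (oxa-π-allyl palladium, β-hydride elimination) should place the double bond on the side fixed by the enol ether, leaving the two stereocentres untouched.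

**Step 6**
Reactants: 8 tert-butyl allyl{[(1S,5R)-5-methyl-4-oxocyclopent-2-en-1-yl]methyl}carbamate
Product: 9 tert-butyl (4R,4aR,7R,7aS)-4,7-dimethyl-6-oxooctahydro-2H-cyclopenta[c]pyridine-2-carboxylate (cis-fused)
Conditions: Fe(acac)3 (0.5 equiv), PhSiH3 (2.5 equiv), EtOH/(CH2OH)2 5:1, 60 °C, degassed
Reagents that add atoms: none
Why: Fe(acac)3 and PhSiH3 in ethanol should give an iron hydride that passes a hydrogen atom to the terminal CH2 of the N-allyl group, so that this carbon becomes the C4 methyl and the secondary radical sits on C4; the radical adds to the enone β-carbon C4a, and the α-keto radical is reduced to the enolate and protonated by the solvent. The closest known reaction type is the iron-catalysed hydrogen-atom-transfer reductive coupling of unactivated alkenes with enones, which is also known in intramolecular form. The piperidine ring closes in 6-exo-trig mode by formation of the C4–C4a bond. C4a is controlled by the CH2N tether on C7a, which can reach only its own face of the cyclopentenone and so gives the cis ring fusion; C4 is controlled by a chair-like transition state with the methyl and the enone carbon C5 both pseudo-equatorial, which places the methyl trans to C5, and this is the less secure of the two elements. The step needs hydrogen-atom transfer to the allyl group and not to the enone, and ring closure faster than reduction of the radical: the electron-rich monosubstituted alkene is the better hydrogen-atom acceptor, and the electron-poor enone carbon is held six atoms from the nucleophilic radical. The C7 methyl next to the ketone should stay trans to the C7a–C1 bond, which is also the more stable arrangement.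

**Step 7**
Reactants: 9 bicyclic N-Boc ketone
Product: 10 tert-butyl (4R,4aR,6S,7R,7aS)-6-hydroxy-4,7-dimethyloctahydro-2H-cyclopenta[c]pyridine-2-carboxylate (hydroxyl cis to the C7 methyl)
Conditions: LiBH(s-Bu)3, THF, −78 °C; then H2O
Reagents that add atoms: none
Why: The bulky hydride should attack the cyclopentanone anti to the adjacent C7 methyl, as in 2-alkylcyclopentanones, giving the C6 alcohol cis to that methyl, which is the C6 epimer required for the inverting esterification.

**Step 8**
Reactants: 10 N-Boc amino alcohol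
Product: 11 (4R,4aR,6S,7R,7aS)-2,4,7-trimethyloctahydro-1H-cyclopenta[c]pyridin-6-ol
Conditions: LiAlH4, THF, reflux
Reagents that add atoms: none
Why: Hydride reduction of the tert-butyl carbamate turns its carbonyl carbon into the N-methyl group without touching any stereocentre.

**Step 9**
Reactants: 12 but-2-ynoic acid; 13 2-(trimethylsilyl)ethanol
Product: 14 2-(trimethylsilyl)ethyl but-2-ynoate
Conditions: DCC (1.1 equiv), DMAP (5 mol %), CH2Cl2, 0 °C to rt
Reagents that add atoms: none
Why: Steglich esterification (carbodiimide activation, DMAP as acyl-transfer catalyst) should give the ynoate without addition to the triple bond when DMAP is kept catalytic and the mixture cold.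

**Step 10**
Reactants: 14 2-(trimethylsilyl)ethyl but-2-ynoate; 15 but-3-enylmagnesium bromide
Product: 16 2-(trimethylsilyl)ethyl (2E)-3-methylhepta-2,6-dienoate
Conditions: CuBr·SMe2 (1.1 equiv), THF, −40 °C; then 14, −78 °C; aq. NH4Cl at −78 °C
Reagents that add atoms: none
Why: Syn carbocupration of the ynoate places the butenyl group and the new hydrogen cis, which gives the E-configured trisubstituted enoate when the vinylcopper is protonated cold.

**Step 11**
Reactants: 16 2-(trimethylsilyl)ethyl (2E)-3-methylhepta-2,6-dienoate; 17 tert-butyl acrylate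
Product: 18 8-tert-butyl 1-[2-(trimethylsilyl)ethyl] (2E,6E)-3-methylocta-2,6-dienedioate
Conditions: second-generation Hoveyda–Grubbs catalyst (3 mol %), 17 (3 equiv), CH2Cl2, 40 °C
Reagents that add atoms: none
Why: Cross-metathesis of the terminal alkene with the acrylate should give the E-enoate, the conjugated trisubstituted alkene being inert to the ruthenium carbene.

**Step 12**
Reactants: 19 vanillin
Product: 20 3-methoxy-4-(triisopropylsilyloxy)benzaldehyde
Conditions: i-Pr3SiCl, imidazole, DMF, rt
Reagents that add atoms: triisopropylsilyl chloride, CC(C)[Si](Cl)(C(C)C)C(C)C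
Why: Phenol silylation gives an aryl silyl ether that should survive amine, thiol, acid, oxidising and Mitsunobu conditions and falls to fluoride together with the silylethyl ester near the end.

**Step 13**
Reactants: 20 silylated vanillin; 21 L-alanine benzyl ester hydrochloride; 18 mixed dienedioate
Product: 23 2-benzyl 4-tert-butyl (2S,3S,4S,5R)-5-[3-methoxy-4-(triisopropylsilyloxy)phenyl]-2-methyl-3-{(3E)-3-methyl-5-oxo-5-[2-(trimethylsilyl)ethoxy]pent-3-en-1-yl}pyrrolidine-2,4-dicarboxylate (aryl and both ring esters on one face; methyl and side chain on the other), via aldimine 22 (not isolated)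
Conditions: Et3N, MgSO4, CH2Cl2, rt; filter, concentrate; then 18, AgOAc (5 mol %), QUINAP (5.5 mol %), i-Pr2NEt (10 mol %), THF, −20 °C to rt
Reagents that add atoms: none
Why: The N,O-chelated silver azomethine ylide (the alanine stereocentre is erased) should undergo an endo 1,3-dipolar cycloaddition with the disubstituted enoate only, its α-carbon bonding to the enoate β-carbon, so that the ligand fixes the quaternary C2 and C3 absolutely, the E-alkene fixes C3/C4 trans and the endo mode puts the C4 ester cis to the C2 ester.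

**Step 14**
Reactants: 23 pyrrolidine (2S,3S,4S,5R)
Product: 24 2-benzyl 4-tert-butyl (2S,3S,4S,5S)-5-[3-methoxy-4-(triisopropylsilyloxy)phenyl]-2-methyl-3-{(3E)-3-methyl-5-oxo-5-[2-(trimethylsilyl)ethoxy]pent-3-en-1-yl}pyrrolidine-2,4-dicarboxylate (aryl trans to the C4 ester, cis to the C2 methyl and the C3 side chain)
Conditions: [Ir{dF(CF3)ppy}2(dtbbpy)]PF6 (1 mol %), PhSH (1 equiv), MeOH, blue LEDs, rt
Reagents that add atoms: none
Why: Light-driven reversible hydrogen-atom transfer at the only α-amino C–H (benzylic C5), relayed by the thiol, should equilibrate C5 to the more stable isomer in which the aryl group is trans to the neighbouring ester, all other centres lacking an abstractable α-amino hydrogen.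

**Step 15**
Reactants: 24 pyrrolidine (2S,3S,4S,5S)
Product: 26 1-benzyl 3-tert-butyl (1R,2S,3S,4S)-2-[3-methoxy-4-(triisopropylsilyloxy)phenyl]-1-methyl-4-{(3E)-3-methyl-5-oxo-5-[2-(trimethylsilyl)ethoxy]pent-3-en-1-yl}cyclobutane-1,3-dicarboxylate, via 1,1-diazene 25 (not isolated)
Conditions: PhI(OH)OTs (2.5 equiv), H2NCO2NH4 (8 equiv), CF3CH2OH, 80 °C
Reagents that add atoms: none
Why: Nitrogen transfer from the iodonitrene to the secondary amine gives a 1,1-diazene whose loss of N2 leaves a singlet 1,4-diradical (benzylic and tertiary α-ester) that should collapse faster than it rotates, so the pyrrolidine contracts to the cyclobutane with retention at both former α-carbons.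

**Step 16**
Reactants: 26 cyclobutane triester
Product: 28 (1R,2S,3S,4S)-3-(tert-butoxycarbonyl)-2-[3-methoxy-4-(triisopropylsilyloxy)phenyl]-1-methyl-4-{(3E)-3-methyl-5-oxo-5-[2-(trimethylsilyl)ethoxy]pent-3-en-1-yl}cyclobutane-1-carboxylic acid, via triethylsilyl ester 27 (not isolated)
Conditions: Pd(OAc)2 (10 mol %), Et3SiH (1.5 equiv), Et3N (0.3 equiv), CH2Cl2, rt; then MeOH, aq. NH4Cl
Reagents that add atoms: none
Why: Palladium-catalysed silane hydrogenolysis of the benzyl ester cleaves only the benzylic C–O bond and should spare the trisubstituted enoate, the tert-butyl and silylethyl esters and the aryl silyl ether, the triethylsilyl ester formed being hydrolysed on work-up.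

**Step 17**
Reactants: 28 quaternary carboxylic acid; 11 amino alcohol
Product: 29 3-tert-butyl 1-[(4R,4aR,6R,7R,7aS)-2,4,7-trimethyloctahydro-1H-cyclopenta[c]pyridin-6-yl] (1R,2S,3S,4S)-2-[3-methoxy-4-(triisopropylsilyloxy)phenyl]-1-methyl-4-{(3E)-3-methyl-5-oxo-5-[2-(trimethylsilyl)ethoxy]pent-3-en-1-yl}cyclobutane-1,3-dicarboxylate
Conditions: 11 (1.3 equiv), PPh3 (1.6 equiv), DIAD (1.6 equiv), THF, 0 °C to rt
Reagents that add atoms: none
Why: In the Mitsunobu esterification the hindered quaternary carboxylate acts only as the nucleophile in an SN2 displacement at the activated C6 of 11, so the ester bond forms with inversion from 6S to the 6R of the target and without attack at the crowded carboxyl carbon.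

**Step 18**
Reactants: 29 mono amino ester
Product: 30 (1R,2S,3S,4S)-2-[3-methoxy-4-(triisopropylsilyloxy)phenyl]-1-methyl-4-{(3E)-3-methyl-5-oxo-5-[2-(trimethylsilyl)ethoxy]pent-3-en-1-yl}cyclobutane-1,3-dicarboxylic acid 1-[(4R,4aR,6R,7R,7aS)-2,4,7-trimethyloctahydro-1H-cyclopenta[c]pyridin-6-yl] ester (free acid at C3)
Conditions: CF3CO2H/CH2Cl2 1:3, 0 °C to rt; evaporate with toluene; pH 7 phosphate buffer
Reagents that add atoms: none
Why: Acidolysis of the tert-butyl ester runs through the tert-butyl cation and should leave the secondary alkyl ester, the silylethyl enoate, the aryl silyl ether and the ring stereocentres intact, the amine being carried as its ammonium salt.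

**Step 19**
Reactants: 30 C3 carboxylic acid; 11 amino alcohol
Product: 31 bis[(4R,4aR,6R,7R,7aS)-2,4,7-trimethyloctahydro-1H-cyclopenta[c]pyridin-6-yl] (1R,2S,3S,4S)-2-[3-methoxy-4-(triisopropylsilyloxy)phenyl]-1-methyl-4-{(3E)-3-methyl-5-oxo-5-[2-(trimethylsilyl)ethoxy]pent-3-en-1-yl}cyclobutane-1,3-dicarboxylate
Conditions: 11 (1.3 equiv), PPh3 (1.6 equiv), DIAD (1.6 equiv), THF, 0 °C to rt
Reagents that add atoms: none
Why: A second Mitsunobu esterification, in which the ring carboxylate displaces the activated C6 oxygen of 11 with inversion, should tolerate the tertiary amine already present because the ammonium carboxylate is acidic enough to protonate the betaine.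

**Step 20**
Reactants: 31 bis amino ester
Product: 32 (1R,2S,3S,4S)-4-[(3E)-4-carboxy-3-methylbut-3-en-1-yl]-2-(4-hydroxy-3-methoxyphenyl)-1-methylcyclobutane-1,3-dicarboxylic acid 1,3-bis[(4R,4aR,6R,7R,7aS)-2,4,7-trimethyloctahydro-1H-cyclopenta[c]pyridin-6-yl] ester (free enoic acid and free phenol)
Conditions: Bu4NF (3 equiv), THF, 0 °C to rt; then AcOH (3 equiv); reversed-phase chromatography
Reagents that add atoms: none
Why: Fluoride attack at silicon fragments the 2-(trimethylsilyl)ethyl ester to the carboxylate, ethylene and Me3SiF and cleaves the aryl silyl ether in the same operation, while the two hindered alkyl esters are not attacked and the C3 ester already sits trans to both neighbours.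

**Step 21**
Reactants: 32 phenolic enoic acid; 11 amino alcohol
Product: 33 target CNP0251577.2
Conditions: 11 (1.2 equiv), PPh3 (1.4 equiv), DIAD (1.4 equiv), THF/CH2Cl2, 0 °C to rt
Reagents that add atoms: none
Why: The third Mitsunobu esterification should be chemoselective because the betaine is protonated by the carboxylic acid (pKa about 5) and not by the hindered guaiacol-type phenol (pKa about 10), as in esterifications of unprotected phenolic acids, so only the carboxylate displaces the activated C6 oxygen of 11, again with inversion.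

**Compound list**
1 | 2-methylcyclopent-2-en-1-one | CC1=CCCC1=O | starting material
2 | nitromethane | C[N+](=O)[O-] | starting material
3 | (2R,3S)-2-methyl-3-(nitromethyl)cyclopentan-1-one | O=C1CC[C@H](C[N+](=O)[O-])[C@H]1C | intermediate
4 | tert-butyl {[(1S,2R)-2-methyl-3-oxocyclopentyl]methyl}carbamate | O=C1CC[C@H](CNC(=O)OC(C)(C)C)[C@H]1C | intermediate
5 | tert-butyl {[(1S,2R)-3-(tert-butyldimethylsilyloxy)-2-methylcyclopent-3-en-1-yl]methyl}carbamate | CC(C)(C)[Si](C)(C)OC1=CC[C@H](CNC(=O)OC(C)(C)C)[C@H]1C | intermediate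
6 | allyl bromide | C=CCBr | starting material
7 | tert-butyl allyl{[(1S,2R)-3-(tert-butyldimethylsilyloxy)-2-methylcyclopent-3-en-1-yl]methyl}carbamate | CC(C)(C)[Si](C)(C)OC1=CC[C@H](CN(CC=C)C(=O)OC(C)(C)C)[C@H]1C | intermediate
8 | tert-butyl allyl{[(1S,5R)-5-methyl-4-oxocyclopent-2-en-1-yl]methyl}carbamate | O=C1C=C[C@H](CN(C(=O)OC(C)(C)C)CC=C)[C@H]1C | intermediate
9 | tert-butyl (4R,4aR,7R,7aS)-4,7-dimethyl-6-oxooctahydro-2H-cyclopenta[c]pyridine-2-carboxylate | O=C1C[C@H]2[C@H](CN(C(=O)OC(C)(C)C)C[C@@H]2C)[C@H]1C | intermediate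
10 | tert-butyl (4R,4aR,6S,7R,7aS)-6-hydroxy-4,7-dimethyloctahydro-2H-cyclopenta[c]pyridine-2-carboxylate | O[C@H]1C[C@H]2[C@H](CN(C(=O)OC(C)(C)C)C[C@@H]2C)[C@H]1C | intermediate
11 | (4R,4aR,6S,7R,7aS)-2,4,7-trimethyloctahydro-1H-cyclopenta[c]pyridin-6-ol | O[C@H]1C[C@H]2[C@H](CN(C)C[C@@H]2C)[C@H]1C | intermediate
12 | but-2-ynoic acid | CC#CC(=O)O | starting material
13 | 2-(trimethylsilyl)ethanol | C[Si](C)(C)CCO | starting material
14 | 2-(trimethylsilyl)ethyl but-2-ynoate | CC#CC(=O)OCC[Si](C)(C)C | intermediate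
15 | but-3-enylmagnesium bromide | C=CCC[Mg]Br | starting material
16 | 2-(trimethylsilyl)ethyl (2E)-3-methylhepta-2,6-dienoate | C=CCC/C(C)=C/C(=O)OCC[Si](C)(C)C | intermediate
17 | tert-butyl acrylate | C=CC(=O)OC(C)(C)C | starting material
18 | 8-tert-butyl 1-[2-(trimethylsilyl)ethyl] (2E,6E)-3-methylocta-2,6-dienedioate | CC(C)(C)OC(=O)/C=C/CC/C(C)=C/C(=O)OCC[Si](C)(C)C | intermediate
19 | vanillin | COc1cc(C=O)ccc1O | starting material
20 | 3-methoxy-4-(triisopropylsilyloxy)benzaldehyde | COc1cc(C=O)ccc1O[Si](C(C)C)(C(C)C)C(C)C | intermediate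
21 | L-alanine benzyl ester hydrochloride | C[C@H](N)C(=O)OCc1ccccc1.Cl | starting material
22 | benzyl N-[(E)-3-methoxy-4-(triisopropylsilyloxy)benzylidene]-L-alaninate | COc1cc(/C=N/[C@@H](C)C(=O)OCc2ccccc2)ccc1O[Si](C(C)C)(C(C)C)C(C)C | intermediate
23 | 2-benzyl 4-tert-butyl (2S,3S,4S,5R)-5-[3-methoxy-4-(triisopropylsilyloxy)phenyl]-2-methyl-3-{(3E)-3-methyl-5-oxo-5-[2-(trimethylsilyl)ethoxy]pent-3-en-1-yl}pyrrolidine-2,4-dicarboxylate | COc1cc([C@@H]2N[C@](C)(C(=O)OCc3ccccc3)[C@@H](CC/C(C)=C/C(=O)OCC[Si](C)(C)C)[C@@H]2C(=O)OC(C)(C)C)ccc1O[Si](C(C)C)(C(C)C)C(C)C | intermediate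
24 | 2-benzyl 4-tert-butyl (2S,3S,4S,5S)-5-[3-methoxy-4-(triisopropylsilyloxy)phenyl]-2-methyl-3-{(3E)-3-methyl-5-oxo-5-[2-(trimethylsilyl)ethoxy]pent-3-en-1-yl}pyrrolidine-2,4-dicarboxylate | COc1cc([C@H]2N[C@](C)(C(=O)OCc3ccccc3)[C@@H](CC/C(C)=C/C(=O)OCC[Si](C)(C)C)[C@@H]2C(=O)OC(C)(C)C)ccc1O[Si](C(C)C)(C(C)C)C(C)C | intermediate
25 | 1,1-diazene (N-nitrene) of pyrrolidine 24 | COc1cc([C@H]2[N+](=[N-])[C@](C)(C(=O)OCc3ccccc3)[C@@H](CC/C(C)=C/C(=O)OCC[Si](C)(C)C)[C@@H]2C(=O)OC(C)(C)C)ccc1O[Si](C(C)C)(C(C)C)C(C)C | intermediate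
26 | 1-benzyl 3-tert-butyl (1R,2S,3S,4S)-2-[3-methoxy-4-(triisopropylsilyloxy)phenyl]-1-methyl-4-{(3E)-3-methyl-5-oxo-5-[2-(trimethylsilyl)ethoxy]pent-3-en-1-yl}cyclobutane-1,3-dicarboxylate | COc1cc([C@@H]2[C@@H](C(=O)OC(C)(C)C)[C@H](CC/C(C)=C/C(=O)OCC[Si](C)(C)C)[C@@]2(C)C(=O)OCc3ccccc3)ccc1O[Si](C(C)C)(C(C)C)C(C)C | intermediate
27 | 3-tert-butyl 1-triethylsilyl (1R,2S,3S,4S)-2-[3-methoxy-4-(triisopropylsilyloxy)phenyl]-1-methyl-4-{(3E)-3-methyl-5-oxo-5-[2-(trimethylsilyl)ethoxy]pent-3-en-1-yl}cyclobutane-1,3-dicarboxylate | COc1cc([C@@H]2[C@@H](C(=O)OC(C)(C)C)[C@H](CC/C(C)=C/C(=O)OCC[Si](C)(C)C)[C@@]2(C)C(=O)O[Si](CC)(CC)CC)ccc1O[Si](C(C)C)(C(C)C)C(C)C | intermediate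
28 | (1R,2S,3S,4S)-3-(tert-butoxycarbonyl)-2-[3-methoxy-4-(triisopropylsilyloxy)phenyl]-1-methyl-4-{(3E)-3-methyl-5-oxo-5-[2-(trimethylsilyl)ethoxy]pent-3-en-1-yl}cyclobutane-1-carboxylic acid | COc1cc([C@@H]2[C@@H](C(=O)OC(C)(C)C)[C@H](CC/C(C)=C/C(=O)OCC[Si](C)(C)C)[C@@]2(C)C(=O)O)ccc1O[Si](C(C)C)(C(C)C)C(C)C | intermediate
29 | 3-tert-butyl 1-[(4R,4aR,6R,7R,7aS)-2,4,7-trimethyloctahydro-1H-cyclopenta[c]pyridin-6-yl] (1R,2S,3S,4S)-2-[3-methoxy-4-(triisopropylsilyloxy)phenyl]-1-methyl-4-{(3E)-3-methyl-5-oxo-5-[2-(trimethylsilyl)ethoxy]pent-3-en-1-yl}cyclobutane-1,3-dicarboxylate | COc1cc([C@@H]2[C@@H](C(=O)OC(C)(C)C)[C@H](CC/C(C)=C/C(=O)OCC[Si](C)(C)C)[C@@]2(C)C(=O)O[C@@H]2C[C@H]3[C@H](CN(C)C[C@@H]3C)[C@H]2C)ccc1O[Si](C(C)C)(C(C)C)C(C)C | intermediate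
30 | (1R,2S,3S,4S)-2-[3-methoxy-4-(triisopropylsilyloxy)phenyl]-1-methyl-4-{(3E)-3-methyl-5-oxo-5-[2-(trimethylsilyl)ethoxy]pent-3-en-1-yl}cyclobutane-1,3-dicarboxylic acid 1-[(4R,4aR,6R,7R,7aS)-2,4,7-trimethyloctahydro-1H-cyclopenta[c]pyridin-6-yl] ester | COc1cc([C@@H]2[C@@H](C(=O)O)[C@H](CC/C(C)=C/C(=O)OCC[Si](C)(C)C)[C@@]2(C)C(=O)O[C@@H]2C[C@H]3[C@H](CN(C)C[C@@H]3C)[C@H]2C)ccc1O[Si](C(C)C)(C(C)C)C(C)C | intermediate
31 | bis[(4R,4aR,6R,7R,7aS)-2,4,7-trimethyloctahydro-1H-cyclopenta[c]pyridin-6-yl] (1R,2S,3S,4S)-2-[3-methoxy-4-(triisopropylsilyloxy)phenyl]-1-methyl-4-{(3E)-3-methyl-5-oxo-5-[2-(trimethylsilyl)ethoxy]pent-3-en-1-yl}cyclobutane-1,3-dicarboxylate | COc1cc([C@@H]2[C@@H](C(=O)O[C@@H]3C[C@H]4[C@H](CN(C)C[C@@H]4C)[C@H]3C)[C@H](CC/C(C)=C/C(=O)OCC[Si](C)(C)C)[C@@]2(C)C(=O)O[C@@H]2C[C@H]3[C@H](CN(C)C[C@@H]3C)[C@H]2C)ccc1O[Si](C(C)C)(C(C)C)C(C)C | intermediate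
32 | (1R,2S,3S,4S)-4-[(3E)-4-carboxy-3-methylbut-3-en-1-yl]-2-(4-hydroxy-3-methoxyphenyl)-1-methylcyclobutane-1,3-dicarboxylic acid 1,3-bis[(4R,4aR,6R,7R,7aS)-2,4,7-trimethyloctahydro-1H-cyclopenta[c]pyridin-6-yl] ester | COc1cc([C@@H]2[C@@H](C(=O)O[C@@H]3C[C@H]4[C@H](CN(C)C[C@@H]4C)[C@H]3C)[C@H](CC/C(C)=C/C(=O)O)[C@@]2(C)C(=O)O[C@@H]2C[C@H]3[C@H](CN(C)C[C@@H]3C)[C@H]2C)ccc1O | intermediate
33 | CNP0251577.2 | COc1cc([C@@H]2[C@@H](C(=O)O[C@@H]3C[C@H]4[C@H](CN(C)C[C@@H]4C)[C@H]3C)[C@H](CC/C(C)=C/C(=O)O[C@@H]3C[C@H]4[C@H](CN(C)C[C@@H]4C)[C@H]3C)[C@@]2(C)C(=O)O[C@@H]2C[C@H]3[C@H](CN(C)C[C@@H]3C)[C@H]2C)ccc1O | target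

**Count and risks**
Total steps: 21. Longest linear sequence: 13 steps (steps 1 to 8, then 17 to 21).

Step 15 (ring contraction). The hypervalent iodine reagent in the fluoroalcohol may oxidise the electron-rich aryl ring or the amine instead of transferring nitrogen, and the 1,4-diradical may fragment into two alkenes in competition with ring closure. The fallback sets out from 24 and comes back at 26. Nitrosation of 24 with tert-butyl nitrite in THF would give the N-nitrosopyrrolidine F1, and zinc in acetic acid at 0 °C would reduce it to the N-aminopyrrolidine F2. Oxidation of F2 with HgO in ether at room temperature would generate the same 1,1-diazene without any iodine reagent or ammonia, and loss of N2 would give 26 with retention.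

Step 14 (C5 equilibration). The equilibrium may stop short of the trans isomer if the thermodynamic bias is small, and thiyl radicals may add reversibly to the side-chain alkene and scramble its geometry. The fallback sets out from 23 and comes back at 26. Nitrosation of 23 would give the (5R)-N-nitrosopyrrolidine F3, whose benzylic C5–H is acidified by the N-nitroso group. A catalytic amount of t-BuOK in THF at low temperature should equilibrate C5 through the α-nitrosamino carbanion to the trans isomer, which is the nitroso compound F1. This is then carried through the N-amino compound F2 to 26 as described for step 15.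

Step 6 (radical ring closure). The two chair-like transition states may lie close in energy, so that the facial selectivity at C4 is poor, and the secondary radical may be reduced before it cyclises.

**Further compounds**
F1 | step 15 | 2-benzyl 4-tert-butyl (2S,3S,4S,5S)-5-[3-methoxy-4-(triisopropylsilyloxy)phenyl]-2-methyl-3-{(3E)-3-methyl-5-oxo-5-[2-(trimethylsilyl)ethoxy]pent-3-en-1-yl}-1-nitrosopyrrolidine-2,4-dicarboxylate | COc1cc([C@H]2N(N=O)[C@](C)(C(=O)OCc3ccccc3)[C@@H](CC/C(C)=C/C(=O)OCC[Si](C)(C)C)[C@@H]2C(=O)OC(C)(C)C)ccc1O[Si](C(C)C)(C(C)C)C(C)C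
F2 | step 15 | 2-benzyl 4-tert-butyl (2S,3S,4S,5S)-1-amino-5-[3-methoxy-4-(triisopropylsilyloxy)phenyl]-2-methyl-3-{(3E)-3-methyl-5-oxo-5-[2-(trimethylsilyl)ethoxy]pent-3-en-1-yl}pyrrolidine-2,4-dicarboxylate | COc1cc([C@H]2N(N)[C@](C)(C(=O)OCc3ccccc3)[C@@H](CC/C(C)=C/C(=O)OCC[Si](C)(C)C)[C@@H]2C(=O)OC(C)(C)C)ccc1O[Si](C(C)C)(C(C)C)C(C)C
F3 | step 14 | 2-benzyl 4-tert-butyl (2S,3S,4S,5R)-5-[3-methoxy-4-(triisopropylsilyloxy)phenyl]-2-methyl-3-{(3E)-3-methyl-5-oxo-5-[2-(trimethylsilyl)ethoxy]pent-3-en-1-yl}-1-nitrosopyrrolidine-2,4-dicarboxylate | COc1cc([C@@H]2N(N=O)[C@](C)(C(=O)OCc3ccccc3)[C@@H](CC/C(C)=C/C(=O)OCC[Si](C)(C)C)[C@@H]2C(=O)OC(C)(C)C)ccc1O[Si](C(C)C)(C(C)C)C(C)C
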